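**Plan**

- Feature (naphthoquinone numbering: C1=O next to C2–OMe and peri to C8–aryl; ring A quinone, ring B benzo): ring A is a 1,4-dione whose C1 and C4 hang on the adjacent arene carbons C8a and C4a, which is a phthalide retron. Its C2–C3 unit bears one OMe and one H, which is a methoxyacetylene equivalent.
- Retrosynthesis: C3–C4 and C1–C2 are cut together, giving 3-sulfonylphthalide 8 and 1-methoxyvinyl sulfone 12. Compound 8 is then cut at the C3–S/lactone unit, at the formyl C–C bond and at the biaryl bond, back to bromo acid 1 and boronic acid 4.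
- Forward: ring B is bought. The biaryl bond is made first, then the formyl carbon is added, then the lactone closes with the sulfone in place. Ring A arises last by anionic [4+2] annulation with 12, which is made in two steps from sulfone 9.
- Stereochemistry: the target is achiral. The stereocentres of 7, 8, 10, 11 and 13 are racemic and are all destroyed on the way.

Key step: step 7

Remark: 1, 4 and 9 are taken as purchasable; racemic compounds (7, 8, 10, 11, 13, F9) are drawn as one enantiomer.

**Route**

Step 1
Reactants: 1 2-bromo-4-methoxybenzoic acid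
Product: 3 N,N-diethyl-2-bromo-4-methoxybenzamide, via acid chloride 2 (not isolated)
Conditions: (COCl)2, DMF (cat.), CH2Cl2, 0 °C → rt; then Et2NH, aq. NaOH, CH2Cl2, 0 °C → rt
Reagents that add atoms: diethylamine, CCNCC; oxalyl chloride, O=C(Cl)C(Cl)=O (chlorine held by 2 only)
Why: Acid chloride formation followed by Schotten–Baumann amidation should install the tertiary amide, which later acts as directing group and latent lactone carbonyl, while the aryl bromide and the ether stay inert.

Step 2
Reactants: 3 N,N-diethyl-2-bromo-4-methoxybenzamide; 4 (3,4-dimethoxyphenyl)boronic acid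
Product: 5 N,N-diethyl-2-(3,4-dimethoxyphenyl)-4-methoxybenzamide
Conditions: Pd(PPh3)4 (5 mol %), K2CO3, DME/H2O, 85 °C
Reagents that add atoms: none
Why: Suzuki–Miyaura coupling, in which zerovalent palladium inserts into the C–Br bond ortho to the amide and the electron-rich boronic acid transmetalates, should form the biaryl bond without touching the amide.

Step 3
Reactants: 5 N,N-diethyl-2-(3,4-dimethoxyphenyl)-4-methoxybenzamide
Product: 6 N,N-diethyl-2-(3,4-dimethoxyphenyl)-6-formyl-4-methoxybenzamide
Conditions: s-BuLi, TMEDA, THF, −78 °C; DMF, −78 → 0 °C; H2O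
Reagents that add atoms: N,N-dimethylformamide, CN(C)C=O
Why: Directed ortho-metalation under kinetic conditions should place lithium at C6, the only free position ortho to the diethylamide (the strongest director present), and DMF formylates it; the low temperature disfavours lithiation of the neighbouring aryl ring.

Step 4
Reactants: 6 N,N-diethyl-2-(3,4-dimethoxyphenyl)-6-formyl-4-methoxybenzamide
Product: 8 rac-7-(3,4-dimethoxyphenyl)-5-methoxy-3-(phenylsulfonyl)isobenzofuran-1(3H)-one, via hydroxyphthalide 7 (not isolated)
Conditions: PhSO2Na, AcOH/H2O (10:1), 100 °C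
Reagents that add atoms: sodium benzenesulfinate, [Na+].[O-]S(=O)c1ccccc1; water, O (taken up in forming 7 and released again)
Why: The ortho-formyl group assists acid-mediated cleavage of the tertiary amide to the pseudo-acid 7, whose acyl-oxocarbenium ion is trapped at sulfur by benzenesulfinic acid (the usual condensation route to 3-sulfonylphthalides); the new stereocentre forms racemic and is lost in step 7.

Step 5
Reactants: 9 (methoxymethylsulfonyl)benzene
Product: 10 rac-2-methoxy-N,N-dimethyl-2-(phenylsulfonyl)ethanamine
Conditions: n-BuLi, THF, −78 °C; CH2=NMe2+ I− (Eschenmoser's salt), −78 °C → rt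
Reagents that add atoms: N,N-dimethylmethyleneiminium iodide, C=[N+](C)C.[I-]
Why: Mannich-type aminomethylation of the α-lithio sulfone with the preformed iminium salt should give the β-amino sulfone; its racemic centre is erased in step 6.

Step 6
Reactants: 10 rac-2-methoxy-N,N-dimethyl-2-(phenylsulfonyl)ethanamine
Product: 12 (1-methoxyethenyl)sulfonylbenzene, via ammonium iodide 11 (not isolated)
Conditions: MeI, MeCN, rt; evaporate excess MeI; K2CO3, MeCN, rt
Reagents that add atoms: iodomethane, CI (methyl held by 11 only)
Why: N-Methylation turns the amine into a leaving group β to the sulfone, and carbonate then brings about a Hofmann-type E1cB elimination, the classical way to α-methylenate through a Mannich base.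

Step 7
Reactants: 8 rac-7-(3,4-dimethoxyphenyl)-5-methoxy-3-(phenylsulfonyl)isobenzofuran-1(3H)-one; 12 (1-methoxyethenyl)sulfonylbenzene
Product: 14 8-(3,4-dimethoxyphenyl)-2,6-dimethoxynaphthalene-1,4-dione, via sulfonyl dihydrodione 13 (not isolated)
Conditions: LiOtBu (3 equiv), THF, −78 °C; 12 (1.5 equiv), −78 °C → rt; pH 7 phosphate buffer
Reagents that add atoms: none
Why: Proposed new method: LiOtBu removes the C3–H of 8 (future C4) and the anion adds to the CH2 terminus of 12 (future C3); the resulting α-methoxy-α-sulfonyl carbanion (future C2) closes ring A by a 6-exo-trig Dieckmann-type attack on the lactone carbonyl (future C1), the lactone opens, and the α-sulfonyl alkoxide expels the first sulfinate to give dione 13. Because C2 of 13 is quaternary, no tautomerisation to a hydroquinone is possible, so a second equivalent of base should deprotonate C3 and E1cB loss of the C2 sulfinate forms C2=C3 and the quinone directly at the right oxidation level. The closest known reaction type is the Hauser–Kraus annulation of 3-sulfonylphthalides with acrylates, enones and vinyl sulfones, which ends at the hydroquinone; the α-alkoxy vinyl sulfone acceptor and the closing sulfinate elimination are the untested parts. No stereocentre is created that survives, since the racemic centres of 8 and 13 both become sp2. The methoxy position is fixed by connectivity, because the methoxy-bearing carbanion carbon can only bond to the lactone carbonyl, which sits beside the aryl-bearing arene carbon; the elimination has to expel sulfinate and not methoxide, which the much lower basicity of sulfinate should secure. Adding excess 12 at −78 °C, so that the phthalide anion is used up before the quinone appears on warming, should prevent a second annulation onto the product.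

**Compound list**

1 | 2-bromo-4-methoxybenzoic acid | COc1ccc(C(=O)O)c(Br)c1 | starting material
2 | 2-bromo-4-methoxybenzoyl chloride | COc1ccc(C(Cl)=O)c(Br)c1 | intermediate (not isolated)
3 | N,N-diethyl-2-bromo-4-methoxybenzamide | CCN(CC)C(=O)c1ccc(OC)cc1Br | intermediate
4 | (3,4-dimethoxyphenyl)boronic acid | COc1ccc(B(O)O)cc1OC | starting material
5 | N,N-diethyl-2-(3,4-dimethoxyphenyl)-4-methoxybenzamide | CCN(CC)C(=O)c1ccc(OC)cc1-c1ccc(OC)c(OC)c1 | intermediate
6 | N,N-diethyl-2-(3,4-dimethoxyphenyl)-6-formyl-4-methoxybenzamide | CCN(CC)C(=O)c1c(C=O)cc(OC)cc1-c1ccc(OC)c(OC)c1 | intermediate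
7 | rac-7-(3,4-dimethoxyphenyl)-3-hydroxy-5-methoxyisobenzofuran-1(3H)-one | O=C1O[C@H](O)c2cc(OC)cc(-c3ccc(OC)c(OC)c3)c12 | intermediate (not isolated)
8 | rac-7-(3,4-dimethoxyphenyl)-5-methoxy-3-(phenylsulfonyl)isobenzofuran-1(3H)-one | O=C1O[C@H](S(=O)(=O)c2ccccc2)c2cc(OC)cc(-c3ccc(OC)c(OC)c3)c12 | intermediate
9 | (methoxymethylsulfonyl)benzene | COCS(=O)(=O)c1ccccc1 | starting material
10 | rac-2-methoxy-N,N-dimethyl-2-(phenylsulfonyl)ethanamine | CO[C@@H](CN(C)C)S(=O)(=O)c1ccccc1 | intermediate
11 | rac-[2-methoxy-2-(phenylsulfonyl)ethyl]trimethylammonium iodide | CO[C@@H](C[N+](C)(C)C)S(=O)(=O)c1ccccc1.[I-] | intermediate (not isolated)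
12 | (1-methoxyethenyl)sulfonylbenzene | C=C(OC)S(=O)(=O)c1ccccc1 | intermediate
13 | rac-8-(3,4-dimethoxyphenyl)-2,6-dimethoxy-2-(phenylsulfonyl)-2,3-dihydronaphthalene-1,4-dione | CO[C@@]1(S(=O)(=O)c2ccccc2)CC(=O)c2cc(OC)cc(-c3ccc(OC)c(OC)c3)c2C1=O | intermediate (not isolated)
14 | 8-(3,4-dimethoxyphenyl)-2,6-dimethoxynaphthalene-1,4-dione | COC1=CC(=O)c2cc(OC)cc(-c3ccc(OC)c(OC)c3)c2C1=O | target

**Count**

Total steps: 7. Longest linear sequence: 5 steps (steps 1, 2, 3, 4 and 7); steps 5 and 6 are the side branch to 12.

**Steps most likely to fail**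

1. Step 7 (proposed new method). Several things may go wrong:
   - The Michael addition to the donor-substituted alkene may be slow or may reverse.
   - The hindered carbanion may fail to close onto the lactone carbonyl shielded by the peri aryl group.
   - The quinone, once formed, may be consumed by a second annulation or by sulfinate addition.

   The fallback uses known chemistry only, sets out from 8 and comes back at 14.
   - Hauser–Kraus annulation of 8 with but-3-en-2-one (LiOtBu, THF, −78 °C → rt) should give 1-[8-(3,4-dimethoxyphenyl)-1,4-dihydroxy-6-methoxynaphthalen-2-yl]ethanone F1.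
   - Double O-methylation (Me2SO4, K2CO3, acetone, reflux) gives 1-[8-(3,4-dimethoxyphenyl)-1,4,6-trimethoxynaphthalen-2-yl]ethanone F2.
   - Baeyer–Villiger oxidation (mCPBA, NaHCO3, CH2Cl2), with migration of the electron-rich aryl group, gives 8-(3,4-dimethoxyphenyl)-1,4,6-trimethoxynaphthalen-2-yl acetate F3.
   - Methanolysis (K2CO3, MeOH) frees 8-(3,4-dimethoxyphenyl)-1,4,6-trimethoxynaphthalen-2-ol F4.
   - Methylation (MeI, K2CO3, DMF) gives 8-(3,4-dimethoxyphenyl)-1,2,4,6-tetramethoxynaphthalene F5.
   - Oxidative demethylation of the 1,4-dimethoxy pair with (NH4)2Ce(NO3)6 in MeCN/H2O at 0 °C should deliver 14, the oxygen pattern being fixed by the acetyl position.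

2. Step 3. Lithiation may stray to the neighbouring aryl ring or to positions ortho to methoxy, with anionic cyclisation onto the amide, or s-BuLi may add to the amide. The fallback replaces directed metalation by carboxylate-directed C–H alkylation, sets out from 1 and 4 and comes back at 6.
   - Suzuki–Miyaura coupling of the free acid 1 with 4 (Pd(PPh3)4, K2CO3, dioxane/H2O, 90 °C) gives 2-(3,4-dimethoxyphenyl)-4-methoxybenzoic acid F6.
   - Pd(OAc)2 (cat.), K2HPO4, CH2Br2, 140 °C effects ortho C–H alkylation and lactonisation to 7-(3,4-dimethoxyphenyl)-5-methoxyisobenzofuran-1(3H)-one F7.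
   - Aminolysis with Et2NH/AlCl3 in 1,2-dichloroethane opens the lactone to N,N-diethyl-2-(3,4-dimethoxyphenyl)-6-(hydroxymethyl)-4-methoxybenzamide F8.
   - MnO2 in CH2Cl2 oxidises the benzylic alcohol to 6.

3. Step 6. Quaternisation or elimination may stall, trimethylamine may add back to the alkene, or the captodative enol-ether sulfone may polymerise or hydrolyse during isolation. The fallback builds the alkene by olefination, sets out from 9 and comes back at 12.
   - Deprotonation of 9 (n-BuLi, 2 equiv, THF, −78 °C) and phosphorylation with ClP(O)(OEt)2 gives diethyl [methoxy(phenylsulfonyl)methyl]phosphonate F9.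
   - Horner–Wadsworth–Emmons reaction of F9 with aqueous formaldehyde and K2CO3 at rt gives 12 under amine-free conditions.

**Further compounds**

F1 | step 7 | 1-[8-(3,4-dimethoxyphenyl)-1,4-dihydroxy-6-methoxynaphthalen-2-yl]ethanone | CC(=O)c1cc(O)c2cc(OC)cc(-c3ccc(OC)c(OC)c3)c2c1O
F2 | step 7 | 1-[8-(3,4-dimethoxyphenyl)-1,4,6-trimethoxynaphthalen-2-yl]ethanone | CC(=O)c1cc(OC)c2cc(OC)cc(-c3ccc(OC)c(OC)c3)c2c1OC
F3 | step 7 | 8-(3,4-dimethoxyphenyl)-1,4,6-trimethoxynaphthalen-2-yl acetate | CC(=O)Oc1cc(OC)c2cc(OC)cc(-c3ccc(OC)c(OC)c3)c2c1OC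
F4 | step 7 | 8-(3,4-dimethoxyphenyl)-1,4,6-trimethoxynaphthalen-2-ol | Oc1cc(OC)c2cc(OC)cc(-c3ccc(OC)c(OC)c3)c2c1OC
F5 | step 7 | 8-(3,4-dimethoxyphenyl)-1,2,4,6-tetramethoxynaphthalene | COc1cc(OC)c2cc(OC)cc(-c3ccc(OC)c(OC)c3)c2c1OC
F6 | step 3 | 2-(3,4-dimethoxyphenyl)-4-methoxybenzoic acid | COc1ccc(C(=O)O)c(-c2ccc(OC)c(OC)c2)c1
F7 | step 3 | 7-(3,4-dimethoxyphenyl)-5-methoxyisobenzofuran-1(3H)-one | O=C1OCc2cc(OC)cc(-c3ccc(OC)c(OC)c3)c12
F8 | step 3 | N,N-diethyl-2-(3,4-dimethoxyphenyl)-6-(hydroxymethyl)-4-methoxybenzamide | CCN(CC)C(=O)c1c(CO)cc(OC)cc1-c1ccc(OC)c(OC)c1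
F9 | step 6 | rac-diethyl [methoxy(phenylsulfonyl)methyl]phosphonate | CCOP(=O)(OCC)[C@H](OC)S(=O)(=O)c1ccccc1
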